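**Strategy.** The A ring is built last, onto a finished B/C unit, by a vinylketene–siloxyalkyne benzannulation. The step exploits the A-ring pattern C5–OH, C6–alkyl, C7–OH, C8–H fused at C4a–C8a. A ketene carbonyl carbon (C5), the two carbons of an alkyl siloxyalkyne (C6, C7) and a diazo carbon (C8) write exactly this pattern onto a C=C bond. One operation forms C8–C8a (Wolff shift), C5–C6, C7–C8 and C4a–C5 and places the chain between the two oxygens. The precursor is a kojic-acid-derived 2-diazoacetyl-4-pyranone carrying O3 as a benzyl ether and the benzyl-protected B ring, partnered with a TIPS ynol ether bearing the TES-protected tertiary alcohol.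

Key step: step 9

Remark: the target has no stereogenic centre or axis, so "single enantiomer" is taken to mean the achiral compound as drawn; no step needs stereocontrol.

Step 1
Reactants: 1 kojic acid, 5-hydroxy-2-(hydroxymethyl)-4H-pyran-4-one
Product: 2 2-bromo-3-hydroxy-6-(hydroxymethyl)-4H-pyran-4-one (6-bromokojic acid)
Conditions: NBS (1.05 equiv), DMF, 0 °C → rt, dark
Reagents that add atoms: N-bromosuccinimide, O=C1CCC(=O)N1Br
Why: Electrophilic bromination of the enol: C6 is the only ring CH ortho to the 5-OH (the enol α-carbon, where kojic acid takes electrophiles in Mannich and hydroxymethylation reactions), whereas C3 is not activated.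

Step 2
Reactants: 2 2-bromo-3-hydroxy-6-(hydroxymethyl)-4H-pyran-4-one
Product: 3 3-(benzyloxy)-2-bromo-6-(hydroxymethyl)-4H-pyran-4-one
Conditions: BnBr (1.1 equiv), K2CO3, DMF, rt
Reagents that add atoms: benzyl bromide, BrCc1ccccc1
Why: Williamson etherification: carbonate ionises only the acidic enolic OH, so the primary alcohol stays free, and anhydrous conditions at room temperature spare the vinylogous acyl bromide.

Step 3
Reactants: 3 3-(benzyloxy)-2-bromo-6-(hydroxymethyl)-4H-pyran-4-one; 4 4-(benzyloxy)phenylboronic acid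
Product: 5 3-(benzyloxy)-2-[4-(benzyloxy)phenyl]-6-(hydroxymethyl)-4H-pyran-4-one
Conditions: Pd(dppf)Cl2 (5 mol %), K2CO3, 1,4-dioxane/H2O (5:1), 80 °C
Reagents that add atoms: none
Why: Suzuki–Miyaura coupling: the C–Br bond sits at the β-position of the pyranone enone, so oxidative addition should be fast, and the free hydroxymethyl group and the benzyl ethers are inert.

Step 4
Reactants: 5 3-(benzyloxy)-2-[4-(benzyloxy)phenyl]-6-(hydroxymethyl)-4H-pyran-4-one
Product: 7 5-(benzyloxy)-6-[4-(benzyloxy)phenyl]-4-oxo-4H-pyran-2-carboxylic acid, via pyranone-2-carbaldehyde 6 (not isolated)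
Conditions: TEMPO (0.2 equiv), PhI(OAc)2 (2.5 equiv), MeCN/H2O (1:1), rt
Reagents that add atoms: water, O
Why: TEMPO/PhI(OAc)2 (oxoammonium) oxidation takes the primary alcohol to aldehyde 6, whose hydrate is favoured on this electron-poor ring and is oxidised on to the acid, while benzyl ethers and the electron-rich aryl ring should be untouched.

Step 5
Reactants: 7 5-(benzyloxy)-6-[4-(benzyloxy)phenyl]-4-oxo-4H-pyran-2-carboxylic acid
Product: 9 1-{5-(benzyloxy)-6-[4-(benzyloxy)phenyl]-4-oxo-4H-pyran-2-yl}-2-diazoethan-1-one, via pyranone-2-carbonyl chloride 8 (not isolated)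
Conditions: (COCl)2, cat. DMF, CH2Cl2, 0 °C → rt, evaporate; CH2N2 (3 equiv), Et2O/THF, −10 → 0 °C
Reagents that add atoms: diazomethane, C=[N+]=[N-]
Why: Acid chloride formation followed by C-acylation of diazomethane (first stage of an Arndt–Eistert sequence); surplus diazomethane removes HCl so no chloromethyl ketone forms, and low temperature with short contact limits cycloaddition to the pyranone C=C.

Step 6
Reactants: 10 methyl pent-4-ynoate
Product: 12 2-methylhex-5-yn-2-ol, via hex-5-yn-2-one 11 (not isolated)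
Conditions: MeMgBr (2.5 equiv), THF, 0 °C → rt; H2O work-up
Reagents that add atoms: methylmagnesium bromide, C[Mg]Br
Why: Double Grignard addition to the ester: ketone 11 is more electrophilic than the ester and is consumed as it forms, giving the tertiary alcohol.

Step 7
Reactants: 12 2-methylhex-5-yn-2-ol
Product: 13 triethyl[(2-methylhex-5-yn-2-yl)oxy]silane
Conditions: TESOTf, 2,6-lutidine, CH2Cl2, −78 → 0 °C
Reagents that add atoms: triethylsilyl trifluoromethanesulfonate, CC[Si](CC)(CC)OS(=O)(=O)C(F)(F)F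
Why: Silylation of a hindered tertiary alcohol with a silyl triflate and a non-nucleophilic base; TES is chosen to survive amide base, peroxide and ketene but to leave with fluoride at the end.

Step 8
Reactants: 13 triethyl[(2-methylhex-5-yn-2-yl)oxy]silane
Product: 16 triethyl{[2-methyl-6-(triisopropylsilyloxy)hex-5-yn-2-yl]oxy}silane, via lithium acetylide 14 (not isolated), via lithium ynolate 15 (not isolated)
Conditions: LiHMDS (2.2 equiv), t-BuOOH (anhydrous), THF, −78 → 0 °C; TIPSOTf, −78 → 0 °C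
Reagents that add atoms: tert-butyl hydroperoxide, CC(C)(C)OO; triisopropylsilyl trifluoromethanesulfonate, CC(C)[Si](C(C)C)(C(C)C)OS(=O)(=O)C(F)(F)F
Why: Julia-type electrophilic oxygen transfer from lithium tert-butyl peroxide to the lithium acetylide gives ynolate 15, which the bulky silyl triflate should trap on oxygen to give a TIPS ynol ether stable to chromatography.

Step 9
Reactants: 9 1-{5-(benzyloxy)-6-[4-(benzyloxy)phenyl]-4-oxo-4H-pyran-2-yl}-2-diazoethan-1-one; 16 triethyl{[2-methyl-6-(triisopropylsilyloxy)hex-5-yn-2-yl]oxy}silane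
Product: 21 3-(benzyloxy)-2-[4-(benzyloxy)phenyl]-5-hydroxy-6-[3-methyl-3-(triethylsilyloxy)butyl]-7-(triisopropylsilyloxy)-4H-chromen-4-one, via pyranonylketene 17 (not isolated), via siloxycyclobutenone 18 (not isolated), via dienylketene 19 (not isolated), via cyclohexadienone tautomer 20 (not isolated)
Conditions: 16 (1.5 equiv), hν (450 nm LED), degassed ClCH2CH2Cl (0.05 M), rt; then 80 °C
Reagents that add atoms: none
Why: Irradiation at 450 nm should excite only the long-wavelength diazocarbonyl band of 9 (the pyranone π→π* band, 18 and the product absorb at shorter wavelength), so N2 loss with Wolff shift of the pyranonyl group to the diazo carbon (C8–C8a) should give ketene 17 without pyranone photochemistry. The polarised ynol ether 16 then adds [2+2], its nucleophilic alkyl-bearing carbon to the ketene carbonyl carbon (C5–C6) and its silyloxy carbon to the ketene α-carbon (C7–C8), giving cyclobutenone 18. At 80 °C 18 opens by 4π electrocyclic ring opening to dienylketene 19, the A ring closes by thermal disrotatory 6π electrocyclisation of the ketene carbon onto the pyranone C3–H (C4a–C5), and dienone 20 enolises to the phenol chelated to the C4 carbonyl. The closest known reaction type is the Danheiser benzannulation of α,β-unsaturated and heteroaryl α-diazo ketones with triisopropylsiloxyalkynes, here applied to a pyranone C=C bond as the ene component. No stereocentre is formed. The regiochemistry needed (chain on C6 between O5 and O7) follows from the ynol ether polarity in the [2+2] step, the closure has only one ring CH next to the ketene-bearing carbon, and the chelated 5-OH is too poor a nucleophile to be acylated by surplus ketene.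

Step 10
Reactants: 21 3-(benzyloxy)-2-[4-(benzyloxy)phenyl]-5-hydroxy-6-[3-methyl-3-(triethylsilyloxy)butyl]-7-(triisopropylsilyloxy)-4H-chromen-4-one
Product: 22 3-(benzyloxy)-2-[4-(benzyloxy)phenyl]-5,7-dihydroxy-6-(3-hydroxy-3-methylbutyl)-4H-chromen-4-one
Conditions: TBAF (2.5 equiv), AcOH (2.5 equiv), THF, 0 °C → rt
Reagents that add atoms: none
Why: Fluoride-mediated desilylation cleaves the aryl TIPS ether and the tertiary TES ether; the acetic acid buffer avoids strongly basic phenoxide, no acid strong enough to ionise the tertiary alcohol or cyclise it onto a flanking phenol is present, and the benzyl ethers are unaffected.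

Step 11
Reactants: 22 3-(benzyloxy)-2-[4-(benzyloxy)phenyl]-5,7-dihydroxy-6-(3-hydroxy-3-methylbutyl)-4H-chromen-4-one
Product: 23 3,5,7-trihydroxy-6-(3-hydroxy-3-methylbutyl)-2-(4-hydroxyphenyl)-4H-chromen-4-one (target)
Conditions: H2 (1 atm), 10% Pd/C, EtOAc/MeOH, rt
Reagents that add atoms: none
Why: Catalytic hydrogenolysis of the two benzyl ethers under neutral conditions; the flavonol C2=C3 bond, the chelated carbonyl and the non-benzylic tertiary alcohol should not be reduced at 1 atm.

**Compound list**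

1 | kojic acid, 5-hydroxy-2-(hydroxymethyl)-4H-pyran-4-one | OCc1cc(=O)c(O)co1 | starting material
2 | 2-bromo-3-hydroxy-6-(hydroxymethyl)-4H-pyran-4-one | OCc1cc(=O)c(O)c(Br)o1 | intermediate
3 | 3-(benzyloxy)-2-bromo-6-(hydroxymethyl)-4H-pyran-4-one | OCc1cc(=O)c(OCc2ccccc2)c(Br)o1 | intermediate
4 | 4-(benzyloxy)phenylboronic acid | OB(O)c1ccc(OCc2ccccc2)cc1 | starting material
5 | 3-(benzyloxy)-2-[4-(benzyloxy)phenyl]-6-(hydroxymethyl)-4H-pyran-4-one | OCc1cc(=O)c(OCc2ccccc2)c(-c2ccc(OCc3ccccc3)cc2)o1 | intermediate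
6 | 5-(benzyloxy)-6-[4-(benzyloxy)phenyl]-4-oxo-4H-pyran-2-carbaldehyde | O=Cc1cc(=O)c(OCc2ccccc2)c(-c2ccc(OCc3ccccc3)cc2)o1 | intermediate (not isolated)
7 | 5-(benzyloxy)-6-[4-(benzyloxy)phenyl]-4-oxo-4H-pyran-2-carboxylic acid | OC(=O)c1cc(=O)c(OCc2ccccc2)c(-c2ccc(OCc3ccccc3)cc2)o1 | intermediate
8 | 5-(benzyloxy)-6-[4-(benzyloxy)phenyl]-4-oxo-4H-pyran-2-carbonyl chloride | ClC(=O)c1cc(=O)c(OCc2ccccc2)c(-c2ccc(OCc3ccccc3)cc2)o1 | intermediate (not isolated)
9 | 1-{5-(benzyloxy)-6-[4-(benzyloxy)phenyl]-4-oxo-4H-pyran-2-yl}-2-diazoethan-1-one | [N-]=[N+]=CC(=O)c1cc(=O)c(OCc2ccccc2)c(-c2ccc(OCc3ccccc3)cc2)o1 | intermediate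
10 | methyl pent-4-ynoate | C#CCCC(=O)OC | starting material
11 | hex-5-yn-2-one | CC(=O)CCC#C | intermediate (not isolated)
12 | 2-methylhex-5-yn-2-ol | CC(C)(O)CCC#C | intermediate
13 | triethyl[(2-methylhex-5-yn-2-yl)oxy]silane | CC(C)(O[Si](CC)(CC)CC)CCC#C | intermediate
14 | lithium 5-methyl-5-(triethylsilyloxy)hex-1-yn-1-ide | CC(C)(O[Si](CC)(CC)CC)CCC#[C-].[Li+] | intermediate (not isolated)
15 | lithium 5-methyl-5-(triethylsilyloxy)hex-1-yn-1-olate | CC(C)(O[Si](CC)(CC)CC)CCC#C[O-].[Li+] | intermediate (not isolated)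
16 | triethyl{[2-methyl-6-(triisopropylsilyloxy)hex-5-yn-2-yl]oxy}silane | CC(C)(O[Si](CC)(CC)CC)CCC#CO[Si](C(C)C)(C(C)C)C(C)C | intermediate
17 | 2-{5-(benzyloxy)-6-[4-(benzyloxy)phenyl]-4-oxo-4H-pyran-2-yl}ethen-1-one (pyranonylketene) | O=C=Cc1cc(=O)c(OCc2ccccc2)c(-c2ccc(OCc3ccccc3)cc2)o1 | intermediate (not isolated)
18 | 4-{5-(benzyloxy)-6-[4-(benzyloxy)phenyl]-4-oxo-4H-pyran-2-yl}-2-[3-methyl-3-(triethylsilyloxy)butyl]-3-(triisopropylsilyloxy)cyclobut-2-en-1-one (racemic) | O=C1C(CCC(C)(C)O[Si](CC)(CC)CC)=C(O[Si](C(C)C)(C(C)C)C(C)C)C1c1cc(=O)c(OCc2ccccc2)c(-c2ccc(OCc3ccccc3)cc2)o1 | intermediate (not isolated)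
19 | dienylketene, 4-{5-(benzyloxy)-6-[4-(benzyloxy)phenyl]-4-oxo-4H-pyran-2-yl}-2-[3-methyl-3-(triethylsilyloxy)butyl]-3-(triisopropylsilyloxy)buta-1,3-dien-1-one, ketene carbon and pyranonyl group cis across the C3=C4 bond | O=C=C(CCC(C)(C)O[Si](CC)(CC)CC)/C(O[Si](C(C)C)(C(C)C)C(C)C)=C\c1cc(=O)c(OCc2ccccc2)c(-c2ccc(OCc3ccccc3)cc2)o1 | intermediate (not isolated)
20 | 3-(benzyloxy)-2-[4-(benzyloxy)phenyl]-6-[3-methyl-3-(triethylsilyloxy)butyl]-7-(triisopropylsilyloxy)-4aH-chromene-4,5-dione (racemic) | O=C1C(CCC(C)(C)O[Si](CC)(CC)CC)=C(O[Si](C(C)C)(C(C)C)C(C)C)C=C2OC(c3ccc(OCc4ccccc4)cc3)=C(OCc3ccccc3)C(=O)C12 | intermediate (not isolated)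
21 | 3-(benzyloxy)-2-[4-(benzyloxy)phenyl]-5-hydroxy-6-[3-methyl-3-(triethylsilyloxy)butyl]-7-(triisopropylsilyloxy)-4H-chromen-4-one | CC(C)(O[Si](CC)(CC)CC)CCc1c(O[Si](C(C)C)(C(C)C)C(C)C)cc2oc(-c3ccc(OCc4ccccc4)cc3)c(OCc3ccccc3)c(=O)c2c1O | intermediate
22 | 3-(benzyloxy)-2-[4-(benzyloxy)phenyl]-5,7-dihydroxy-6-(3-hydroxy-3-methylbutyl)-4H-chromen-4-one | CC(C)(O)CCc1c(O)cc2oc(-c3ccc(OCc4ccccc4)cc3)c(OCc3ccccc3)c(=O)c2c1O | intermediate
23 | 3,5,7-trihydroxy-6-(3-hydroxy-3-methylbutyl)-2-(4-hydroxyphenyl)-4H-chromen-4-one | CC(C)(O)CCc1c(O)cc2oc(-c3ccc(O)cc3)c(O)c(=O)c2c1O | target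

**Totals**

Total step count: 11. Longest linear sequence: 8 steps (steps 1–5, 9, 10, 11); the alkyne branch (steps 6–8) joins at step 9.

**Steps most likely to fail**

Step 9. The diazo ketone may be lost to light-driven or carbene-type side reactions before the Wolff shift, or the ketene may dimerise before the alkyne traps it. The fallback makes the same ketene thermally and in the dark. It sets out from 9: a silver-catalysed Wolff rearrangement in aqueous dioxane (PhCO2Ag, Et3N; Arndt–Eistert homologation) should give 2-{5-(benzyloxy)-6-[4-(benzyloxy)phenyl]-4-oxo-4H-pyran-2-yl}acetic acid F1. Oxalyl chloride at 0 °C converts it to the acid chloride F2. Slow addition of Et3N to F2 and siloxyalkyne 16 in toluene generates ketene 17 by dehydrochlorination; it is trapped as cyclobutenone 18, and heating carries 18 through 19 and 20. The fallback rejoins the route at 21.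

Step 5. Diazomethane may add as a 1,3-dipole to the doubly activated pyranone C=C bond instead of (or after) being acylated, and the acid chloride may degrade. The fallback avoids diazomethane and the acid chloride. It sets out from 7: EDC/HOBt coupling with N,O-dimethylhydroxylamine gives the Weinreb amide F3, and MeMgBr at −78 °C gives the methyl ketone F4. LiHMDS with 2,2,2-trifluoroethyl trifluoroacetate gives the trifluoroacetyl ketone F5, and detrifluoroacetylative diazo transfer (MsN3, Et3N, H2O, MeCN) returns to the route at 9.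

Step 8. Oxygen transfer to the acetylide may be incomplete, and the ynolate may be silylated on carbon or hydrolysed on work-up. The fallback builds the ynolate by rearrangement instead of oxidation. It sets out from 13: oxidative cleavage of the terminal alkyne (RuCl3 cat., NaIO4, buffered with NaHCO3) gives 4-methyl-4-(triethylsilyloxy)pentanoic acid F6, and TMSCHN2 gives its methyl ester F7. Kowalski homologation (LiCHBr2 from CH2Br2/LiTMP at −78 °C, then n-BuLi and warming) passes through 1,1-dibromo-5-methyl-5-(triethylsilyloxy)hexan-2-one F8 as its lithium enolate. Rearrangement of the derived carbenoid gives ynolate 15, and TIPSOTf returns to the route at 16.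

**Further compounds**

F1 | step 9 | 2-{5-(benzyloxy)-6-[4-(benzyloxy)phenyl]-4-oxo-4H-pyran-2-yl}acetic acid | OC(=O)Cc1cc(=O)c(OCc2ccccc2)c(-c2ccc(OCc3ccccc3)cc2)o1
F2 | step 9 | 2-{5-(benzyloxy)-6-[4-(benzyloxy)phenyl]-4-oxo-4H-pyran-2-yl}acetyl chloride | ClC(=O)Cc1cc(=O)c(OCc2ccccc2)c(-c2ccc(OCc3ccccc3)cc2)o1
F3 | step 5 | 5-(benzyloxy)-6-[4-(benzyloxy)phenyl]-N-methoxy-N-methyl-4-oxo-4H-pyran-2-carboxamide | CON(C)C(=O)c1cc(=O)c(OCc2ccccc2)c(-c2ccc(OCc3ccccc3)cc2)o1
F4 | step 5 | 2-acetyl-5-(benzyloxy)-6-[4-(benzyloxy)phenyl]-4H-pyran-4-one | CC(=O)c1cc(=O)c(OCc2ccccc2)c(-c2ccc(OCc3ccccc3)cc2)o1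
F5 | step 5 | 1-{5-(benzyloxy)-6-[4-(benzyloxy)phenyl]-4-oxo-4H-pyran-2-yl}-4,4,4-trifluorobutane-1,3-dione | O=C(CC(=O)C(F)(F)F)c1cc(=O)c(OCc2ccccc2)c(-c2ccc(OCc3ccccc3)cc2)o1
F6 | step 8 | 4-methyl-4-(triethylsilyloxy)pentanoic acid | CC(C)(O[Si](CC)(CC)CC)CCC(O)=O
F7 | step 8 | methyl 4-methyl-4-(triethylsilyloxy)pentanoate | CC(C)(O[Si](CC)(CC)CC)CCC(=O)OC
F8 | step 8 | 1,1-dibromo-5-methyl-5-(triethylsilyloxy)hexan-2-one | CC(C)(O[Si](CC)(CC)CC)CCC(=O)C(Br)Br
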